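**Retrosynthetic overview**

1. The target is a fisetinidol-(4α→6)-flavan-3,4-diol. Rings A, C and B are the benzo, pyran and catechol rings of the upper unit; rings D, F and E are those of the lower unit.
2. The C4 hydroxyl of ring F comes last, by NaBH4 reduction of the (2R,3R)-dihydroflavonol after debenzylation. Ring F (O1–C2 bond) comes from acid cyclization of a 2'-O-MOM chalcone epoxide built on the acetyl group of ring D (Claisen–Schmidt, then Juliá–Colonna).
3. Key disconnection: C4–C4a of ring C. C4 of ring C is a diarylmethine bonded to C4a of ring A and C6 of ring D and trans to the C3 hydroxyl, so this bond and the C3 oxygen both come from a C3–C4 trans-epoxide opened by ring A.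
4. The epoxide comes from Shi epoxidation of an E-alkene. The alkene comes from cross-metathesis of a ring-D vinylacetophenone with a branched allyl aryl ether, whose C2–O1 bond and C2 configuration are set by iridium-catalysed allylic etherification.
5. Ring order: ring C (step 10), then ring F (step 13).

Key step: step 10

Assumption: the (Sa,Sc,Sc) phosphoramidite is taken to give the S ether 7 in step 4; if the first run gives the R ether, the ligand antipode is used and nothing else changes.

**Route**

Step 1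
Reactants: 1 3,4-bis(benzyloxy)benzaldehyde
Product: 2 ethyl (E)-3-[3,4-bis(benzyloxy)phenyl]prop-2-enoate
Conditions: triethyl phosphonoacetate, NaH, THF, 0 °C → rt
Reagents that add atoms: triethyl phosphonoacetate, CCOC(=O)CP(=O)(OCC)OCC
Why: Horner–Wadsworth–Emmons olefination of a non-enolisable aryl aldehyde with a stabilized phosphonate should give the E-cinnamate.

Step 2
Reactants: 2 ethyl (E)-3-[3,4-bis(benzyloxy)phenyl]prop-2-enoate
Product: 3 (E)-3-[3,4-bis(benzyloxy)phenyl]prop-2-en-1-ol
Conditions: i-Bu2AlH (2.2 equiv), CH2Cl2, −78 → 0 °C; aq. KNaC4H4O6 work-up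
Reagents that add atoms: none
Why: 1,2-reduction of a conjugated ester by an aluminium hydride should give the allylic alcohol and leave the alkene and the benzyl ethers alone.

Step 3
Reactants: 3 (E)-3-[3,4-bis(benzyloxy)phenyl]prop-2-en-1-ol
Product: 4 (E)-3-[3,4-bis(benzyloxy)phenyl]prop-2-en-1-yl methyl carbonate
Conditions: ClCO2Me, pyridine, CH2Cl2, 0 °C
Reagents that add atoms: methyl chloroformate, COC(=O)Cl
Why: O-acylation of a primary allylic alcohol with a chloroformate gives the linear carbonate needed as the allyl electrophile.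

Step 4
Reactants: 4 (E)-3-[3,4-bis(benzyloxy)phenyl]prop-2-en-1-yl methyl carbonate; 5 3-(benzyloxy)phenol
Product: 7 (S)-1,2-bis(benzyloxy)-4-[1-[3-(benzyloxy)phenoxy]prop-2-en-1-yl]benzene, via lithium 3-(benzyloxy)phenoxide 6 (not isolated)
Conditions: 5, n-BuLi, THF, 0 °C; then 4, [Ir(cod)Cl]2 (2 mol%), (Sa,Sc,Sc)-(1,1'-binaphthalene-2,2'-diyl) N,N-bis(1-phenylethyl)phosphoramidite (4 mol%), THF, 50 °C
Reagents that add atoms: none
Why: Iridium-catalysed asymmetric allylic etherification, in which the aryloxide attacks the aryl-substituted terminus of the allyl–iridium intermediate formed by decarboxylative ionization, should give the branched ether, with the C2 stereocentre set by the chiral phosphoramidite.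

Step 5
Reactants: 8 1-(5-bromo-2,4-dihydroxyphenyl)ethanone
Product: 9 1-[4-(benzyloxy)-5-bromo-2-hydroxyphenyl]ethanone
Conditions: BnBr (1.05 equiv), K2CO3, acetone, reflux
Reagents that add atoms: benzyl bromide, BrCc1ccccc1
Why: Williamson etherification should go at the 4-hydroxyl, because the 2-hydroxyl is held in a hydrogen bond to the acetyl carbonyl and is much less nucleophilic.

Step 6
Reactants: 9 1-[4-(benzyloxy)-5-bromo-2-hydroxyphenyl]ethanone
Product: 10 1-[4-(benzyloxy)-5-bromo-2-(methoxymethoxy)phenyl]ethanone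
Conditions: MOMCl, i-Pr2NEt, CH2Cl2, 0 °C → rt
Reagents that add atoms: chloromethyl methyl ether, COCCl
Why: Acetal protection of the remaining phenol with the reactive chloromethyl ether masks the future ring-F oxygen as an acid-removable MOM ether.

Step 7
Reactants: 10 1-[4-(benzyloxy)-5-bromo-2-(methoxymethoxy)phenyl]ethanone
Product: 11 1-[4-(benzyloxy)-5-ethenyl-2-(methoxymethoxy)phenyl]ethanone
Conditions: vinylboronic acid pinacol ester, PdCl2(dppf) (3 mol%), K2CO3, dioxane/H2O, 80 °C
Reagents that add atoms: 4,4,5,5-tetramethyl-2-vinyl-1,3,2-dioxaborolane, C=CB1OC(C)(C)C(C)(C)O1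
Why: Suzuki–Miyaura vinylation of an aryl bromide is reliable beside a ketone, a MOM ether and a benzyl ether.

Step 8
Reactants: 7 (S)-1,2-bis(benzyloxy)-4-[1-[3-(benzyloxy)phenoxy]prop-2-en-1-yl]benzene; 11 1-[4-(benzyloxy)-5-ethenyl-2-(methoxymethoxy)phenyl]ethanone
Product: 12 1-[4-(benzyloxy)-5-[(1E,3S)-3-[3,4-bis(benzyloxy)phenyl]-3-[3-(benzyloxy)phenoxy]prop-1-en-1-yl]-2-(methoxymethoxy)phenyl]ethanone
Conditions: second-generation Hoveyda–Grubbs catalyst RuCl2(H2IMes)(=CH-C6H4-2-O-i-Pr) (5–10 mol%), 11 (2 equiv), 1,4-benzoquinone (10 mol%), CH2Cl2, 40 °C, argon sweep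
Reagents that add atoms: none
Why: Olefin cross-metathesis of a terminal allylic ether with a styrene, driven by loss of ethylene, should give the conjugated E-alkene under thermodynamic control without touching the allylic stereocentre.

Step 9
Reactants: 12 the E-alkene
Product: 13 1-[4-(benzyloxy)-5-[(2R,3S)-3-[(R)-[3,4-bis(benzyloxy)phenyl][3-(benzyloxy)phenoxy]methyl]oxiran-2-yl]-2-(methoxymethoxy)phenyl]ethanone (trans-epoxide, anti to the aryloxy group)
Conditions: D-fructose-derived Shi ketone (30 mol%), Oxone (2KHSO5·KHSO4·K2SO4), K2CO3, Bu4NHSO4 (cat.), MeCN/CH2(OMe)2, aq. Na2B4O7/Na2EDTA buffer (pH about 10.5), 0 °C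
Reagents that add atoms: potassium peroxymonosulfate (oxidant of Oxone), [K+].[O-]S(=O)(=O)OO
Why: Shi asymmetric epoxidation, in which the chiral dioxirane transfers oxygen through a spiro transition state, should give the trans-epoxide in the same facial sense as (R,R)-stilbene oxide from trans-stilbene, under reagent control that overrides the allylic stereocentre, while the basic buffer protects the acid-labile benzylic epoxide.

Step 10
Reactants: 13 the anti epoxy aryl ether
Product: 14 1-[4-(benzyloxy)-5-[(2R,3S,4S)-7-(benzyloxy)-2-[3,4-bis(benzyloxy)phenyl]-3-hydroxy-3,4-dihydro-2H-chromen-4-yl]-2-(methoxymethoxy)phenyl]ethanone (2,3-trans-3,4-trans)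
Conditions: InBr3 (10 mol%), 4 Å MS, CH2Cl2 (0.01 M), −20 → 0 °C
Reagents that add atoms: none
Why: InBr3 binds the oxirane oxygen and lengthens the C4–O bond, which is benzylic to the 2-benzyloxy-4-(methoxymethoxy)aryl ring D, and the carbon of the 3-(benzyloxy)phenoxy ring that is ortho to the ether oxygen and para to the benzyloxy group attacks C4 from the face opposite the departing oxygen, after which loss of a proton restores the arene. The closest known reaction is the Lewis-acid intramolecular Friedel–Crafts epoxy-arene cyclization of aryl ethers of 3-aryl-2,3-epoxy alcohols to trans-4-arylchroman-3-ols. Ring C closes in the 6-endo mode at the oxirane, because the 5-exo opening at C3 has no cation-stabilizing group and C3 is deactivated by the neighbouring C2–O bond. C4 is set by inversion of the oxirane carbon fixed in step 9, so the new aryl–C4 bond stands trans to the C3 hydroxyl, while C3 keeps its oxygen and configuration and C2 is untouched; if the opening drifts to a free benzylic cation, the chair-like closure with both aryl groups and the oxygen equatorial leads to the same 2,3-trans-3,4-trans isomer. The step needs endo regioselectivity (secured by benzylic activation at C4), attack para and not ortho to the benzyloxy group (secured by the crowding of the carbon between the two oxygens), and suppression of the hydride shift to the benzyl ketone and of MOM loss (addressed by catalytic InBr3, a non-coordinating solvent, low temperature and the acetyl group, which tempers the cation).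

Step 11
Reactants: 14 the 4-arylflavan-3-ol acetophenone; 1 3,4-bis(benzyloxy)benzaldehyde
Product: 15 (E)-1-[4-(benzyloxy)-5-[(2R,3S,4S)-7-(benzyloxy)-2-[3,4-bis(benzyloxy)phenyl]-3-hydroxy-3,4-dihydro-2H-chromen-4-yl]-2-(methoxymethoxy)phenyl]-3-[3,4-bis(benzyloxy)phenyl]prop-2-en-1-one
Conditions: 1 (1.2 equiv), KOH, EtOH/THF, rt
Reagents that add atoms: none
Why: Claisen–Schmidt condensation of the only enolisable ketone with a non-enolisable aldehyde should give the E-chalcone, and the fully benzylated flavan unit has no free phenol through which base could open ring C.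

Step 12
Reactants: 15 the chalcone
Product: 16 [4-(benzyloxy)-5-[(2R,3S,4S)-7-(benzyloxy)-2-[3,4-bis(benzyloxy)phenyl]-3-hydroxy-3,4-dihydro-2H-chromen-4-yl]-2-(methoxymethoxy)phenyl][(2R,3S)-3-[3,4-bis(benzyloxy)phenyl]oxiran-2-yl]methanone
Conditions: poly-L-leucine, urea–H2O2, DBU, THF, rt
Reagents that add atoms: hydrogen peroxide (as urea–hydrogen peroxide), OO
Why: Juliá–Colonna epoxidation, a Weitz–Scheffer addition of hydroperoxide steered by the helical poly-L-leucine, should give the (αR,βS) trans-epoxide under catalyst control, and the minor diastereomer is separable because the upper unit is already chiral.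

Step 13
Reactants: 16 the chalcone epoxide
Product: 18 (2R,3R)-7-(benzyloxy)-6-[(2R,3S,4S)-7-(benzyloxy)-2-[3,4-bis(benzyloxy)phenyl]-3-hydroxy-3,4-dihydro-2H-chromen-4-yl]-2-[3,4-bis(benzyloxy)phenyl]-3-hydroxy-2,3-dihydro-4H-chromen-4-one, via 2'-hydroxy chalcone epoxide 17 (not isolated)
Conditions: conc. HCl, MeOH/THF, 50 °C
Reagents that add atoms: none
Why: Acid removes the MOM acetal, and the freed phenol opens the oxirane at the benzylic β-carbon in a 6-endo ring closure with inversion, so C2 of ring F becomes R and trans to the retained C3 oxygen, which is also the thermodynamically preferred diequatorial arrangement.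

Step 14
Reactants: 18 the hexabenzyl dihydroflavonol
Product: 19 (2R,3R)-2-(3,4-dihydroxyphenyl)-6-[(2R,3S,4R)-2-(3,4-dihydroxyphenyl)-3,7-dihydroxy-3,4-dihydro-2H-chromen-4-yl]-3,7-dihydroxy-2,3-dihydro-4H-chromen-4-one
Conditions: H2 (1 atm), Pd(OH)2/C, THF/MeOH, rt
Reagents that add atoms: none
Why: Catalytic hydrogenolysis should cleave the six benzyl ethers, and it is placed before the ketone reduction so that no hydrogenolysis-prone benzylic C4 hydroxyl is yet present; the cyclic benzylic ethers and the vinylogous-ester-like ketone should survive at 1 atm if the reaction is stopped at completion.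

Step 15
Reactants: 19 the free dihydroflavonol
Product: 20 (2R,3S,4R)-2-(3,4-dihydroxyphenyl)-6-[(2R,3S,4R)-2-(3,4-dihydroxyphenyl)-3,7-dihydroxy-3,4-dihydro-2H-chromen-4-yl]-3,4-dihydro-2H-chromene-3,4,7-triol (CNP0280090.3)
Conditions: NaBH4, EtOH, 0 °C → rt; work-up at pH 6, Sephadex LH-20
Reagents that add atoms: none
Why: Borohydride reduction of a 2,3-trans dihydroflavonol should deliver hydride axially to the half-chair and give the equatorial C4 hydroxyl trans to the C3 hydroxyl (2,3-trans-3,4-trans), and the near-neutral work-up protects the acid-labile benzylic alcohol.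

**Compound list**

1 | 3,4-bis(benzyloxy)benzaldehyde | O=Cc1ccc(OCc2ccccc2)c(OCc2ccccc2)c1 | starting material
2 | ethyl (E)-3-[3,4-bis(benzyloxy)phenyl]prop-2-enoate | CCOC(=O)/C=C/c1ccc(OCc2ccccc2)c(OCc2ccccc2)c1 | intermediate
3 | (E)-3-[3,4-bis(benzyloxy)phenyl]prop-2-en-1-ol | OC/C=C/c1ccc(OCc2ccccc2)c(OCc2ccccc2)c1 | intermediate
4 | (E)-3-[3,4-bis(benzyloxy)phenyl]prop-2-en-1-yl methyl carbonate | COC(=O)OC/C=C/c1ccc(OCc2ccccc2)c(OCc2ccccc2)c1 | intermediate
5 | 3-(benzyloxy)phenol | Oc1cccc(OCc2ccccc2)c1 | starting material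
6 | lithium 3-(benzyloxy)phenoxide | [Li+].[O-]c1cccc(OCc2ccccc2)c1 | intermediate (not isolated)
7 | (S)-1,2-bis(benzyloxy)-4-[1-[3-(benzyloxy)phenoxy]prop-2-en-1-yl]benzene | c1ccccc1COc1cccc(c1)O[C@H](c1ccc(OCc2ccccc2)c(OCc2ccccc2)c1)C=C | intermediate
8 | 1-(5-bromo-2,4-dihydroxyphenyl)ethanone | CC(=O)c1cc(Br)c(O)cc1O | starting material
9 | 1-[4-(benzyloxy)-5-bromo-2-hydroxyphenyl]ethanone | CC(=O)c1cc(Br)c(OCc2ccccc2)cc1O | intermediate
10 | 1-[4-(benzyloxy)-5-bromo-2-(methoxymethoxy)phenyl]ethanone | CC(=O)c1cc(Br)c(OCc2ccccc2)cc1OCOC | intermediate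
11 | 1-[4-(benzyloxy)-5-ethenyl-2-(methoxymethoxy)phenyl]ethanone | CC(=O)c1cc(C=C)c(OCc2ccccc2)cc1OCOC | intermediate
12 | 1-[4-(benzyloxy)-5-[(1E,3S)-3-[3,4-bis(benzyloxy)phenyl]-3-[3-(benzyloxy)phenoxy]prop-1-en-1-yl]-2-(methoxymethoxy)phenyl]ethanone | c1ccccc1COc1cccc(c1)O[C@H](c1ccc(OCc2ccccc2)c(OCc2ccccc2)c1)/C=C/c1cc(C(C)=O)c(OCOC)cc1OCc1ccccc1 | intermediate
13 | 1-[4-(benzyloxy)-5-[(2R,3S)-3-[(R)-[3,4-bis(benzyloxy)phenyl][3-(benzyloxy)phenoxy]methyl]oxiran-2-yl]-2-(methoxymethoxy)phenyl]ethanone | c1ccccc1COc1cccc(c1)O[C@H](c1ccc(OCc2ccccc2)c(OCc2ccccc2)c1)[C@H]1O[C@@H]1c1cc(C(C)=O)c(OCOC)cc1OCc1ccccc1 | intermediate (key-step precursor)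
14 | 1-[4-(benzyloxy)-5-[(2R,3S,4S)-7-(benzyloxy)-2-[3,4-bis(benzyloxy)phenyl]-3-hydroxy-3,4-dihydro-2H-chromen-4-yl]-2-(methoxymethoxy)phenyl]ethanone | c1ccccc1COc1ccc2c(c1)O[C@H](c1ccc(OCc3ccccc3)c(OCc3ccccc3)c1)[C@@H](O)[C@@H]2c1cc(C(C)=O)c(OCOC)cc1OCc1ccccc1 | intermediate (key-step product)
15 | (E)-chalcone of 14 with 3,4-bis(benzyloxy)benzaldehyde | c1ccccc1COc1ccc2c(c1)O[C@H](c1ccc(OCc3ccccc3)c(OCc3ccccc3)c1)[C@@H](O)[C@@H]2c1cc(C(=O)/C=C/c2ccc(OCc3ccccc3)c(OCc3ccccc3)c2)c(OCOC)cc1OCc1ccccc1 | intermediate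
16 | (αR,βS)-chalcone epoxide, 2'-O-MOM | c1ccccc1COc1ccc2c(c1)O[C@H](c1ccc(OCc3ccccc3)c(OCc3ccccc3)c1)[C@@H](O)[C@@H]2c1cc(C(=O)[C@@H]2O[C@H]2c2ccc(OCc3ccccc3)c(OCc3ccccc3)c2)c(OCOC)cc1OCc1ccccc1 | intermediate
17 | (αR,βS)-2'-hydroxy chalcone epoxide | c1ccccc1COc1ccc2c(c1)O[C@H](c1ccc(OCc3ccccc3)c(OCc3ccccc3)c1)[C@@H](O)[C@@H]2c1cc(C(=O)[C@@H]2O[C@H]2c2ccc(OCc3ccccc3)c(OCc3ccccc3)c2)c(O)cc1OCc1ccccc1 | intermediate (not isolated)
18 | hexabenzyl (2R,3R)-dihydroflavonol bearing the (2R,3S,4S)-flavan-3-ol at C6 | c1ccccc1COc1ccc2c(c1)O[C@H](c1ccc(OCc3ccccc3)c(OCc3ccccc3)c1)[C@@H](O)[C@@H]2c1cc2c(cc1OCc1ccccc1)O[C@H](c1ccc(OCc3ccccc3)c(OCc3ccccc3)c1)[C@@H](O)C2=O | intermediate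
19 | (2R,3R)-2-(3,4-dihydroxyphenyl)-6-[(2R,3S,4R)-2-(3,4-dihydroxyphenyl)-3,7-dihydroxy-3,4-dihydro-2H-chromen-4-yl]-3,7-dihydroxy-2,3-dihydro-4H-chromen-4-one | Oc1ccc2c(c1)O[C@H](c1ccc(O)c(O)c1)[C@@H](O)[C@@H]2c1cc2c(cc1O)O[C@H](c1ccc(O)c(O)c1)[C@@H](O)C2=O | intermediate
20 | (2R,3S,4R)-2-(3,4-dihydroxyphenyl)-6-[(2R,3S,4R)-2-(3,4-dihydroxyphenyl)-3,7-dihydroxy-3,4-dihydro-2H-chromen-4-yl]-3,4-dihydro-2H-chromene-3,4,7-triol | Oc1ccc2c(c1)O[C@H](c1ccc(O)c(O)c1)[C@@H](O)[C@@H]2c1cc2c(cc1O)O[C@H](c1ccc(O)c(O)c1)[C@@H](O)[C@@H]2O | target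

**Step count and risk**

Total step count: 15. Longest linear sequence: 12 steps (steps 1–4 and 8–15, from aldehyde 1); steps 5–7 form the three-step side branch to 11.

Steps most likely to fail:

1. Step 10 (key cyclization). The opened epoxide may undergo a hydride shift from C3 to C4 (Meinwald-type rearrangement to the benzyl ketone) faster than arylation, or the Lewis acid may strip the MOM ether that is chelated to the acetyl group. The fallback sets out from 13 and separates ring opening from C–C bond formation. The oxirane is opened at the benzylic C4 with phenylmethanethiol and K2CO3 in THF/MeOH, a base-mediated SN2 opening at the carbon remote from the oxygenated C2, to give the β-hydroxy benzyl sulfide F1. Thiophilic activation of F1 with AgBF4 in CH2Cl2 at 0 °C then releases the benzylic cation, which ring A captures through the chair-like all-equatorial transition state. This returns to the route at 14.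

2. Step 13 (acid cyclization to the dihydroflavonol). Methanolysis of the benzylic oxirane carbon and acid-induced aroyl migration may compete with closure by the freed phenol, and partial ionization may erode the 2,3-trans selectivity. The fallback sets out from 16. Phenylmethanethiol and SnCl4 in CH2Cl2 at −20 °C open the oxirane at the β-carbon and remove the MOM group in the same operation, giving the α,2'-dihydroxy-β-(benzylsulfanyl)dihydrochalcone F2, in which the α-configuration is retained. AgBF4 in CH2Cl2 at 0 °C then ionizes the C–S bond, and the phenol closes ring F with the aryl group equatorial. This returns to the route at 18.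

3. Step 8 (cross-metathesis). Productive metathesis between two hindered partners may be slow, because the ortho-benzyloxy styrene can hold ruthenium as a chelate and homodimerize, and a ruthenium hydride may isomerize the allylic ether. The fallback sets out from 7 and uses bromide 10 in place of 11. Ether 7 is cross-metathesized with the small, reactive vinylboronic acid pinacol ester (second-generation Hoveyda–Grubbs catalyst, CH2Cl2, 40 °C) to give the (S,E)-alkenylboronate F3. Suzuki–Miyaura coupling of F3 with 10 (Pd(OAc)2, SPhos, K3PO4, THF/H2O, 40 °C) then forms the aryl–alkene bond; the mild conditions are chosen so that oxidative addition of the aryl bromide outruns ionization of the allylic aryl ether by zerovalent palladium. This returns to the route at 12.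

**Further compounds**

F1 | step 10 | β-hydroxy benzyl sulfide from opening of 13 at C4 (C3 hydroxyl retained, C4 inverted) | c1ccccc1COc1cccc(c1)O[C@H](c1ccc(OCc2ccccc2)c(OCc2ccccc2)c1)[C@@H](O)[C@@H](SCc1ccccc1)c1cc(C(C)=O)c(OCOC)cc1OCc1ccccc1
F2 | step 13 | α,2'-dihydroxy-β-(benzylsulfanyl)dihydrochalcone from 16 (α-configuration retained, β-carbon as a mixture) | c1ccccc1COc1ccc2c(c1)O[C@H](c1ccc(OCc3ccccc3)c(OCc3ccccc3)c1)[C@@H](O)[C@@H]2c1cc(C(=O)[C@H](O)C(SCc2ccccc2)c2ccc(OCc3ccccc3)c(OCc3ccccc3)c2)c(O)cc1OCc1ccccc1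
F3 | step 8 | (S,E)-2-[3-[3,4-bis(benzyloxy)phenyl]-3-[3-(benzyloxy)phenoxy]prop-1-en-1-yl]-4,4,5,5-tetramethyl-1,3,2-dioxaborolane | c1ccccc1COc1cccc(c1)O[C@H](c1ccc(OCc2ccccc2)c(OCc2ccccc2)c1)/C=C/B1OC(C)(C)C(C)(C)O1
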